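The route rests on disconnecting the indole pyrrole ring of didemnimide D at C3–C3a and N1–C2. A Larock heteroannulation joins 5-bromo-2-iodoaniline to a silyl alkyne that already carries the imidazolyl maleimide; in one operation it closes the pyrrole ring, sets the maleimide at indole C3 and places bromine at C6 only. The feature exploited is the benzene ring of the indole: C7a (bearing N1) and C3a are adjacent, and C6 with its bromine is para to C3a. The precursor is an N-(2,4-dimethoxybenzyl)maleimide with 1-methylimidazol-5-yl at C3 and a (triethylsilyl)ethynyl group at C4; triethylsilyl is preferred to trimethylsilyl because it resists carbonate and directs insertion more firmly.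

Key step: step 4

Remark: the target has no stereocentre and no stereogenic double bond, so no stereocontrol is needed; maleimide positions are numbered as in 1H-pyrrole-2,5-dione.

Step 1
Reactants: 1 2,3-dibromomaleic anhydride; 2 2,4-dimethoxybenzylamine
Product: 4 3,4-dibromo-1-(2,4-dimethoxybenzyl)-1H-pyrrole-2,5-dione, via maleamic acid 3 (not isolated)
Conditions: AcOH, rt, then 100 °C
Reagents that add atoms: none
Why: Amine 2 should open anhydride 1 to maleamic acid 3, which hot acetic acid dehydrates to the imide (anhydride-to-imide condensation), while the acidic medium keeps the amine from displacing the vinylic bromides by addition–elimination.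

Step 2
Reactants: 4 3,4-dibromo-1-(2,4-dimethoxybenzyl)-1H-pyrrole-2,5-dione; 5 1-methyl-5-(tributylstannyl)-1H-imidazole
Product: 6 3-bromo-1-(2,4-dimethoxybenzyl)-4-(1-methyl-1H-imidazol-5-yl)-1H-pyrrole-2,5-dione
Conditions: Pd2(dba)3 (2.5 mol %), AsPh3 (10 mol %), CuI (10 mol %), DMF, 50 °C; 4 in slight excess (1.2 equiv)
Reagents that add atoms: none
Why: Stille coupling at the strongly activated vinylogous acyl bromide should run under mild conditions, and because the electron-rich imidazole makes the remaining C–Br bond of 6 slower in oxidative addition, the coupling should stop at the mono-adduct when 4 is in slight excess and the weakly nucleophilic ligand AsPh3 is used.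

Step 3
Reactants: 6 3-bromo-1-(2,4-dimethoxybenzyl)-4-(1-methyl-1H-imidazol-5-yl)-1H-pyrrole-2,5-dione; 7 ethynyltriethylsilane
Product: 8 1-(2,4-dimethoxybenzyl)-3-(1-methyl-1H-imidazol-5-yl)-4-[(triethylsilyl)ethynyl]-1H-pyrrole-2,5-dione
Conditions: PdCl2(PPh3)2 (5 mol %), CuI (5 mol %), iPr2NEt, THF, rt
Reagents that add atoms: none
Why: Sonogashira coupling of the vinylogous acyl bromide, which should add oxidatively to zerovalent palladium at room temperature, with the hindered base iPr2NEt chosen because it cannot displace bromide by addition–elimination.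

Step 4
Reactants: 8 1-(2,4-dimethoxybenzyl)-3-(1-methyl-1H-imidazol-5-yl)-4-[(triethylsilyl)ethynyl]-1H-pyrrole-2,5-dione; 9 5-bromo-2-iodoaniline
Product: 10 3-[6-bromo-2-(triethylsilyl)-1H-indol-3-yl]-1-(2,4-dimethoxybenzyl)-4-(1-methyl-1H-imidazol-5-yl)-1H-pyrrole-2,5-dione
Conditions: Pd(OAc)2 (10 mol %), LiCl (1 equiv), Na2CO3 (3 equiv), DMF, 100 °C; 9 in excess (1.5 equiv)
Reagents that add atoms: none
Why: Pd(OAc)2, a divalent palladium salt, is reduced in situ to zerovalent palladium, which inserts into the C–I bond of 9; the arylpalladium iodide then adds syn across the alkyne of 8, the aryl carbon (future C3a) bonding to the alkyne carbon next to the maleimide (future C3) and palladium to the silicon-bearing carbon (future C2), after which the aniline nitrogen displaces halide on palladium and C–N reductive elimination forms N1–C2. The closest known reaction is the Larock heteroannulation of 2-iodoanilines with aryl- or alkenyl-substituted silyl alkynes, which gives 2-silyl-3-substituted indoles. The one ring formed, the indole pyrrole ring, is closed in a [3+2] sense (N1, C7a and C3a from 9; C2 and C3 from 8), the closing event being C–N reductive elimination from a six-membered azapalladacycle. No stereocentre is created. The step needs insertion regioselectivity, which the bulky triethylsilyl group should secure because it prefers the carbon bound to palladium and so ends up beside nitrogen, and it needs C–I over C–Br chemoselectivity, which the weaker C–I bond, the ligand-free catalyst and the excess of 9 should secure. If the aniline instead first adds conjugately to the silicon-bearing alkyne carbon, intramolecular Heck closure of the resulting enamine should lead to the same indole.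

Step 5
Reactants: 10 3-[6-bromo-2-(triethylsilyl)-1H-indol-3-yl]-1-(2,4-dimethoxybenzyl)-4-(1-methyl-1H-imidazol-5-yl)-1H-pyrrole-2,5-dione
Product: 12 didemnimide D [3-(6-bromo-1H-indol-3-yl)-4-(1-methyl-1H-imidazol-5-yl)-1H-pyrrole-2,5-dione], via desilylated N-protected imide 11 (not isolated)
Conditions: CF3CO2H, anisole, rt, then 75 °C
Reagents that add atoms: none
Why: CF3CO2H should protonate indole C2 ipso to silicon to give a β-silyl-stabilised cation that loses the triethylsilyl group at room temperature (protodesilylation), and on warming it should ionise the N–CH2 bond of the 2,4-dimethoxybenzyl imide to a stabilised benzyl cation that anisole traps by Friedel–Crafts alkylation (acidolytic N-debenzylation).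

Compound list
1 | 2,3-dibromomaleic anhydride | O=C1OC(=O)C(Br)=C1Br | starting material
2 | 2,4-dimethoxybenzylamine | NCc1ccc(OC)cc1OC | starting material
3 | (2Z)-2,3-dibromo-4-[(2,4-dimethoxybenzyl)amino]-4-oxobut-2-enoic acid (maleamic acid) | OC(=O)/C(Br)=C(Br)\C(=O)NCc1ccc(OC)cc1OC | intermediate
4 | 3,4-dibromo-1-(2,4-dimethoxybenzyl)-1H-pyrrole-2,5-dione | O=C1C(Br)=C(Br)C(=O)N1Cc1ccc(OC)cc1OC | intermediate
5 | 1-methyl-5-(tributylstannyl)-1H-imidazole | CCCC[Sn](CCCC)(CCCC)c1cncn1C | starting material
6 | 3-bromo-1-(2,4-dimethoxybenzyl)-4-(1-methyl-1H-imidazol-5-yl)-1H-pyrrole-2,5-dione | Cn1cncc1C1=C(Br)C(=O)N(Cc2ccc(OC)cc2OC)C1=O | intermediate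
7 | ethynyltriethylsilane | C#C[Si](CC)(CC)CC | starting material
8 | 1-(2,4-dimethoxybenzyl)-3-(1-methyl-1H-imidazol-5-yl)-4-[(triethylsilyl)ethynyl]-1H-pyrrole-2,5-dione | Cn1cncc1C1=C(C#C[Si](CC)(CC)CC)C(=O)N(Cc2ccc(OC)cc2OC)C1=O | intermediate
9 | 5-bromo-2-iodoaniline | Nc1cc(Br)ccc1I | starting material
10 | 3-[6-bromo-2-(triethylsilyl)-1H-indol-3-yl]-1-(2,4-dimethoxybenzyl)-4-(1-methyl-1H-imidazol-5-yl)-1H-pyrrole-2,5-dione | Cn1cncc1C1=C(c2c([Si](CC)(CC)CC)[nH]c3cc(Br)ccc23)C(=O)N(Cc2ccc(OC)cc2OC)C1=O | intermediate
11 | 3-(6-bromo-1H-indol-3-yl)-1-(2,4-dimethoxybenzyl)-4-(1-methyl-1H-imidazol-5-yl)-1H-pyrrole-2,5-dione | Cn1cncc1C1=C(c2c[nH]c3cc(Br)ccc23)C(=O)N(Cc2ccc(OC)cc2OC)C1=O | intermediate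
12 | didemnimide D, 3-(6-bromo-1H-indol-3-yl)-4-(1-methyl-1H-imidazol-5-yl)-1H-pyrrole-2,5-dione | Cn1cncc1C1=C(c2c[nH]c3cc(Br)ccc23)C(=O)NC1=O | target

Total step count: 5. Longest linear sequence: 5 steps (1 → 4 → 6 → 8 → 10 → 12).

Steps most likely to fail

Step 4 (key step). What may go wrong: base-induced loss of the alkynyl silyl group before insertion, insertion with the opposite regiochemistry, binding of palladium by imidazole N3, stalling after conjugate addition of the aniline, or further reaction at the C–Br bond of the product. The fallback brings the indole in intact instead of building it. It sets out from dibromide 4. Commercial 6-bromoindole is deprotonated with EtMgBr in THF/toluene to (6-bromoindol-1-yl)magnesium bromide F1. C3 of F1 adds to 4 and expels bromide (addition–elimination), which should give 3-bromo-4-(6-bromo-1H-indol-3-yl)-1-(2,4-dimethoxybenzyl)-1H-pyrrole-2,5-dione F2. Stille coupling of F2 with stannane 5 (Pd2(dba)3, AsPh3, CuI, DMF, 60 °C), selective for the vinylogous acyl bromide over the aryl bromide, should give 11. The route is rejoined at 11, which the heating stage of step 5 converts into 12.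

Step 2. What may go wrong: double coupling to the bis(imidazolyl)maleimide, quaternisation of imidazole N3 by addition–elimination at a C–Br carbon, or protodestannylation. The fallback builds the maleimide ring with the imidazole already in place, so that no double coupling can occur. It sets out from amine 2. Amide coupling with commercial (1-methyl-1H-imidazol-5-yl)acetic acid hydrochloride (EDC·HCl, HOBt, iPr2NEt, DMF) should give N-(2,4-dimethoxybenzyl)-2-(1-methyl-1H-imidazol-5-yl)acetamide F3. Condensation with diethyl oxalate (KOtBu, THF, 0 °C to rt, then acid; N-acylation and Claisen-type ring closure) should give 1-(2,4-dimethoxybenzyl)-3-hydroxy-4-(1-methyl-1H-imidazol-5-yl)-1H-pyrrole-2,5-dione F4. Oxalyl bromide with catalytic DMF in CH2Cl2 (Vilsmeier-type halogenation of the vinylogous acid) should convert F4 into bromide 6, where the route is rejoined.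

Step 3. What may go wrong: addition–elimination of the amine base or of the copper acetylide at the C–Br carbon, oxidative homocoupling of the alkyne, or copper binding to imidazole N3. The fallback is an amine-free and copper-free Stille alkynylation with a preformed tin acetylide. It sets out from alkyne 7. n-BuLi (THF, −78 °C) gives lithium (triethylsilyl)acetylide F5, which Bu3SnCl converts into tributyl[(triethylsilyl)ethynyl]stannane F6. Coupling of F6 with bromide 6 (Pd2(dba)3, AsPh3, toluene, 80 °C) should give 8, where the route is rejoined.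

Further compounds
F1 | step 4 | (6-bromoindol-1-yl)magnesium bromide | Br[Mg]n1ccc2ccc(Br)cc21
F2 | step 4 | 3-bromo-4-(6-bromo-1H-indol-3-yl)-1-(2,4-dimethoxybenzyl)-1H-pyrrole-2,5-dione | O=C1C(Br)=C(c2c[nH]c3cc(Br)ccc23)C(=O)N1Cc1ccc(OC)cc1OC
F3 | step 2 | N-(2,4-dimethoxybenzyl)-2-(1-methyl-1H-imidazol-5-yl)acetamide | Cn1cncc1CC(=O)NCc1ccc(OC)cc1OC
F4 | step 2 | 1-(2,4-dimethoxybenzyl)-3-hydroxy-4-(1-methyl-1H-imidazol-5-yl)-1H-pyrrole-2,5-dione | Cn1cncc1C1=C(O)C(=O)N(Cc2ccc(OC)cc2OC)C1=O
F5 | step 3 | lithium (triethylsilyl)acetylide | [Li]C#C[Si](CC)(CC)CC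
F6 | step 3 | tributyl[(triethylsilyl)ethynyl]stannane | CCCC[Sn](CCCC)(CCCC)C#C[Si](CC)(CC)CC
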